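In a one-step world one time constant tells the whole story: wait long enough and the charge has become product. This flask has a feed and two drains instead.

    catalyst + target ⇌ idle complex (K1 = 1.2 /M, k1 = 0.11 /M/s, Ea1 = 62.0 kJ/mol, ΔH1 = 4.00 kJ/mol)
    solid substrate ⇌ starting material, rate k2*(cs2 - [starting material]) while solid is left; crystals form when [starting material] > cs2 (cs2 = 0.35 M, k2 = 1.3 /s)
    starting material → side product (k3 = 2.5 /s, Ea3 = 69.0 kJ/mol)
    starting material + catalyst → catalyst + target (k4 = 320 /M/s, Ea4 = 36.0 kJ/mol)
    (constants at 40 °C)

common to all: solid substrate 2.1 M; catalyst 4.2 mM; time 15 s
- larch: temperature 40 °C
- cedar: temperature 25 °C
- elm: temperature 10 °C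

* the flask that comes out highest in amount of target, in percent of the solid substrate charged, or "all alike" when all lie within 1.5 percentage points (larch / cedar / elm / all alike)
* target at the end, in percent of the solid substrate charged, larch
* target at the end, in percent of the solid substrate charged, cedar
* target at the end, in percent of the solid substrate charged, elm

- amounts and yields of target count idle complex too
- given per volume of solution although it is solid: solid substrate
- constants are those at 40 °C; use the activation energies and enthalpies for any other temperature
- at the start none of the solid substrate is in solution
- what has only dissolved of solid substrate counts as not reacted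

Start with a bench rule: two first-order drains on one pool share it by their rate constants. Solid substrate feeds the pool of starting material. Hold [catalyst] at its charge and leave idle complex aside, so the step to target is pseudo-first-order. In larch it drains at 1.34 /s against 2.5 /s for the step to side product, a ratio of 0.538. Call this ratio of the target drain to the side drain the split S, the selectivity factor; the target's share is S/(1+S). The side step has the higher activation energy, 69.0 kJ/mol against 36.0 kJ/mol, so cooling raises S to 1.02 in cedar and 2.06 in elm. The shares are 35.0% in larch, 50.4% in cedar and 67.3% in elm.

The rule says where material goes, not whether it gets there in time. So solve both ends. Let L be the sum of the drains: 3.84 /s in larch, 1.33 /s in cedar, 0.461 /s in elm. With a very large L, dissolving sets the pace, with time constant 0.769 s. With a very small L, [starting material] sits near 0.35 M and the drains set it, with time constant 1/L. Join the ends by adding the two in series. The charge is 6.00 times the solubility, so the clearing time is that multiple of the sum: 6.18 s in larch, 9.13 s in cedar, 17.6 s in elm. Against 15 s the ratios are 0.412, 0.609 and 1.17, so elm lies past the border.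

Commit to the shares for larch and cedar. For elm, subtract the filling lag 1/(k2+L), here 0.568 s, with the dissolving coefficient as k2. Then 81.9% of the charge reacts, which gives 55.1% target, still more than the share reckoned for cedar. The forecast also names elm, with 33%, 49% and 54% for larch, cedar and elm, each below mine, and it says “cooling improves selectivity”.

The simulation gives 33.4%, 49.1% and 54.0% for larch, cedar and elm, so elm comes out highest. Carry S to a neighbour of cedar charged with 0.0071 M of catalyst: S becomes 1.72, a share of 63.2%, and that flask gives 61.9%. In larch the target has come to rest: at 150 s it still stands at 33.4%, though idle complex grows from 39.2% of the catalyst at 15.0 s to 45.6%. The target in cedar holds at 49.1%. The target in elm has not come to rest: 19% of its charge is still there, solid or dissolved, at 15.0 s, and the share reckoned for elm makes that 12.8% of the charge as target. At 150 s elm stands at 66.5%, a gain of 12 percentage points.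

The numbers are assumed; what happens was integrated by code.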